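**Plan**

- Retrosynthesis: the C8 ester and C13 acetate are cut first. The γ-ylidene butenolide (C5=C6, C12=O) goes back to a furan (C6, C7, C11, C12) by singlet-oxygen oxidation and loss of water. Then C2=C3 is cut by olefin metathesis together with the O–C1 bond of the oxygen bridge, and last the C5–C6 bond (furyllithium plus epoxide) and the C8–C9 bond (Grignard addition).
- Enabling feature: in the tetrahydrofuran ring the two methylene carbons C2 and C3 lie between the hemiketal carbon C1 (ketone oxidation level) and the tertiary ether carbon C4. That ring is therefore a reduced, closed cis γ-hydroxy enone, and joining a C1 vinyl ketone to a C4 vinyl carbinol at C2=C3 lets the C4 hydroxyl add to C1 unaided.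
- Forward order: 3,4-disubstituted furan, then the C8–C10 chain, then the C3–C5 unit on furan carbon C6, then the ten-membered carbocycle and the oxygen bridge in one step. After that come saturation of C2=C3, the C13 acetate, the C8 ester, and the butenolide last.
- Stereochemistry: C10 comes from (S)-3-bromo-2-methylpropan-1-ol. C4 and the side-chain carbinol C2′ both come from (R)-2-methylglycidol. C8 is set by CBS reduction, C1 is imposed by C4 through the bridge, and the C5=C6 geometry is imposed by the ring.

Key step: step 17

Remark: germacranolide numbering is used for all intermediates (C1 hemiketal carbon, C2/C3 ring CH2 pair, C4 tertiary ether carbon, C6 and C12 the furan α-carbons, C7 and C11 the furan β-carbons, C8 carbinol carbon, C10 the CH(CH3) carbon, C13 the CH2O carbon); the bromo alcohol and the glycidol are assumed to be purchasable, and the epimer mixtures formed at C8 (Grignard addition), C1 (vinyl addition) and C6 (photooxygenation) are carried on because each centre is erased in the following step.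

**Route**

Step 1
Reactants: 1 diethyl furan-3,4-dicarboxylate
Product: 2 furan-3,4-diyldimethanol
Conditions: LiAlH4, THF, 0 °C to rt; then H2O
Reagents that add atoms: none
Why: Hydride reduction of both esters with LiAlH4 should give the symmetric diol while the furan ring is left untouched.

Step 2
Reactants: 2 furan-3,4-diyldimethanol
Product: 3 [4-(tert-butyldiphenylsilyloxymethyl)furan-3-yl]methanol
Conditions: NaH (1.0 equiv), THF, 0 °C; then TBDPSCl (1.0 equiv), rt
Reagents that add atoms: tert-butyl(chloro)diphenylsilane, CC(C)(C)[Si](Cl)(c1ccccc1)c1ccccc1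
Why: Monosilylation of a symmetric diol through its monosodium alkoxide should set the future C13 oxygen (silyl ether) apart from the future C8 carbon (free CH2OH).

Step 3
Reactants: 3 [4-(tert-butyldiphenylsilyloxymethyl)furan-3-yl]methanol
Product: 4 4-(tert-butyldiphenylsilyloxymethyl)furan-3-carbaldehyde
Conditions: MnO2, CH2Cl2, rt
Reagents that add atoms: none
Why: MnO2 oxidation of a furylmethanol (a benzylic-type alcohol) should stop at the aldehyde and leave the silyl ether alone.

Step 4
Reactants: 5 (S)-3-bromo-2-methylpropan-1-ol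
Product: 6 (S)-(3-bromo-2-methylpropoxy)(tert-butyl)dimethylsilane
Conditions: TBSCl, imidazole, CH2Cl2, 0 °C to rt
Reagents that add atoms: tert-butyl(chloro)dimethylsilane, CC(C)(C)[Si](C)(C)Cl
Why: Standard silylation of a primary alcohol protects the future C1 oxygen and does not touch the stereocenter that becomes C10.

Step 5
Reactants: 6 (S)-(3-bromo-2-methylpropoxy)(tert-butyl)dimethylsilane; 4 4-(tert-butyldiphenylsilyloxymethyl)furan-3-carbaldehyde
Product: 8 (8RS,10R)-furyl carbinol (C8 epimers), via Grignard reagent 7 (not isolated)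
Conditions: Mg, I2 (cat.), THF, 50 °C; then 4, THF, −78 to 0 °C; then H2O
Reagents that add atoms: none
Why: Grignard formation from the primary bromide and 1,2-addition to the aldehyde should form the C8–C9 bond, with C8 formed unselectively because it is oxidised in the next step and C10 untouched.

Step 6
Reactants: 8 (8RS,10R)-furyl carbinol
Product: 9 (10R)-furyl ketone
Conditions: Dess–Martin periodinane, pyridine, CH2Cl2, 0 °C to rt
Reagents that add atoms: none
Why: Dess–Martin oxidation of the secondary carbinol under buffered conditions should give the aryl ketone without endangering C10, which is β to the new carbonyl.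

Step 7
Reactants: 9 (10R)-furyl ketone
Product: 10 (8R,10R)-furyl carbinol
Conditions: (S)-2-methyl-CBS-oxazaborolidine (0.2 equiv), BH3·SMe2, THF, −20 °C; then MeOH
Reagents that add atoms: none
Why: Corey–Bakshi–Shibata reduction of an aryl alkyl ketone, with the substituted furyl group as the large and the CH2 chain as the small substituent, should give the (8R)-alcohol under control of the (S)-catalyst.

Step 8
Reactants: 11 (R)-2-methylglycidol
Product: 12 (S)-triethyl[(2-methyloxiran-2-yl)methoxy]silane
Conditions: TESCl, imidazole, CH2Cl2, 0 °C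
Reagents that add atoms: chlorotriethylsilane, CC[Si](Cl)(CC)CC
Why: Silylation of the primary alcohol leaves the epoxide and its quaternary stereocenter intact, and the descriptor changes only through the priority rules.

Step 9
Reactants: 10 (8R,10R)-furyl carbinol; 12 (S)-triethyl[(2-methyloxiran-2-yl)methoxy]silane
Product: 14 (4S,8R,10R)-diol with the CH2–C(CH3)(OH)–CH2OSiEt3 chain on furan C6, via dilithio species 13 (not isolated)
Conditions: n-BuLi (2.3 equiv), THF, −78 to 0 °C; then 12, 0 °C to rt; then H2O
Reagents that add atoms: none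
Why: Alkoxide-directed ortho-lithiation of a 3-furyl carbinol should place lithium on the α-carbon C6 next to the C8 alkoxide (the bulky silyloxymethyl group on the other side is a poor director), and the furyllithium should open the epoxide by SN2 attack at its CH2 group, so that C4 is taken over from (R)-2-methylglycidol without any bond to the stereocenter being broken.

Step 10
Reactants: 14 (4S,8R,10R)-diol
Product: 15 (4S,8R,10R)-C8 tert-butyldimethylsilyl ether with free C4 hydroxyl
Conditions: TBSOTf (1.1 equiv), 2,6-lutidine, CH2Cl2, −78 °C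
Reagents that add atoms: tert-butyldimethylsilyl trifluoromethanesulfonate, CC(C)(C)[Si](C)(C)OS(=O)(=O)C(F)(F)F
Why: Silyl ether formation with one equivalent of TBSOTf at low temperature should take the secondary C8 hydroxyl much faster than the tertiary C4 hydroxyl on steric grounds.

Step 11
Reactants: 15 (4S,8R,10R)-C8 silyl ether
Product: 16 (4S,8R,10R)-α-hydroxy aldehyde (C3 aldehyde)
Conditions: (COCl)2, DMSO, CH2Cl2, −78 to −40 °C; then Et3N, −78 °C to rt
Reagents that add atoms: none
Why: Under Swern conditions a primary triethylsilyl ether is cleaved by the chlorosulfonium salt and oxidised in the same flask, while the tert-butylsilyl ethers and the tertiary alcohol are expected to survive, so the aldehyde should form without a separate deprotection.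

Step 12
Reactants: 16 (4S,8R,10R)-α-hydroxy aldehyde
Product: 17 (4S,8R,10R)-tertiary vinyl carbinol
Conditions: Ph3PCH3Br, KOtBu, THF, 0 °C; then 16, −78 to 0 °C
Reagents that add atoms: methyltriphenylphosphonium bromide, C[P+](c1ccccc1)(c1ccccc1)c1ccccc1.[Br-]
Why: Wittig methylenation with excess unstabilised ylide (one equivalent is held as the C4 alkoxide) should give the vinyl group on C4 with the quaternary centre unchanged.

Step 13
Reactants: 17 (4S,8R,10R)-tertiary vinyl carbinol
Product: 18 (4S,8R,10R)-C1 primary alcohol
Conditions: HF·pyridine, pyridine, THF, 0 °C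
Reagents that add atoms: none
Why: Buffered fluoride desilylation should remove the unhindered primary tert-butyldimethylsilyl ether at C1 faster than the hindered secondary one at C8 and the primary tert-butyldiphenylsilyl ether at C13.

Step 14
Reactants: 18 (4S,8R,10R)-C1 primary alcohol
Product: 19 (4S,8R,10R)-C1 aldehyde
Conditions: Dess–Martin periodinane, pyridine, CH2Cl2, 0 °C
Reagents that add atoms: none
Why: Dess–Martin oxidation under buffered conditions should give the α-methyl aldehyde without epimerising C10, and the tertiary allylic alcohol cannot be oxidised.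

Step 15
Reactants: 19 (4S,8R,10R)-C1 aldehyde
Product: 20 (4S,8R,10R)-C1 allylic alcohol (C1 epimers)
Conditions: CH2=CHMgBr (3 equiv), THF, −78 °C; then H2O
Reagents that add atoms: vinylmagnesium bromide, C=C[Mg]Br
Why: Grignard 1,2-addition at low temperature should give the allylic alcohol as a mixture at C1, which does not matter because C1 becomes a ketone in the next step.

Step 16
Reactants: 20 (4S,8R,10R)-C1 allylic alcohol
Product: 21 (4S,8R,10R)-vinyl ketone with free C4 vinyl carbinol
Conditions: Dess–Martin periodinane, pyridine, CH2Cl2, 0 °C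
Reagents that add atoms: none
Why: Dess–Martin oxidation of the secondary allylic alcohol should give the vinyl ketone under mild conditions while the tertiary C4 carbinol stays free for the next step.

Step 17
Reactants: 21 (4S,8R,10R)-vinyl ketone
Product: 23 (1R,4S,8R,10R)-furan-fused bridged 2,5-dihydrofuran hemiketal, via cis hydroxy enone 22 (not isolated)
Conditions: second-generation Hoveyda–Grubbs catalyst RuCl2(H2IMes)(=CH-C6H4-2-OiPr) (10 mol%), toluene (0.001 M), 80 °C, argon sparge
Reagents that add atoms: none
Why: The ruthenium alkylidene should load on the vinyl group of the free tertiary allylic alcohol, add to the enone vinyl group by [2+2] cycloaddition and cycloreversion and expel ethene, which is ring-closing metathesis as known for ten-membered carbocycles and for enone partners. The carbocycle closes through the new C2=C3 bond, helped by the furan, which already holds four ring atoms coplanar, and the five-membered ring closes by 5-exo-trig addition of the C4 hydroxyl to the C1 carbonyl of 22, the known cyclisation of cis γ-hydroxy enones to 2,5-dihydrofuran-2-ols. The only new stereocenter, C1, is dictated by C4, because a one-atom oxygen bridge can span C1 and C4 of the ten-membered ring on one face only (C1 is R here and becomes S by priority once C2=C3 is saturated). The step needs the Z olefin, and only the Z enone can be trapped as the hemiketal, which drains it from the reversible metathesis manifold, while high dilution suppresses dimers. C4 is quaternary, so the dihydrofuranol cannot lose water to a furan, and the silyl ethers and the aromatic furan are inert to the catalyst.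

Step 18
Reactants: 23 (1R,4S,8R,10R)-dihydrofuran hemiketal
Product: 24 (1S,4R,8R,10R)-tetrahydrofuran hemiketal
Conditions: 2-nitrobenzenesulfonyl hydrazide, Et3N, CH2Cl2, rt
Reagents that add atoms: none
Why: Diimide reduction should deliver hydrogen to the strained cis-disubstituted C2=C3 bond without reducing the furan or cleaving the furylmethyl C–O bonds, and the descriptors at C1 and C4 change only through the priority rules.

Step 19
Reactants: 24 (1S,4R,8R,10R)-tetrahydrofuran hemiketal
Product: 25 (1S,4R,8R,10R)-C8,C13-diol
Conditions: Bu4NF, AcOH, THF, 0 °C to rt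
Reagents that add atoms: none
Why: Fluoride desilylation should cleave both silyl ethers, and the acetic acid buffer should keep the hemiketal from opening to an enolisable ketone, so that C10 is not epimerised.

Step 20
Reactants: 25 (1S,4R,8R,10R)-C8,C13-diol
Product: 26 (1S,4R,8R,10R)-C13 acetate with free C8 hydroxyl
Conditions: AcCl (1.05 equiv), 2,4,6-collidine, CH2Cl2, −78 °C
Reagents that add atoms: acetyl chloride, CC(=O)Cl
Why: Selective acylation with acetyl chloride and a hindered pyridine base at low temperature should take the primary C13 hydroxyl in preference to the hindered secondary C8 hydroxyl and the tertiary hemiketal hydroxyl.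

Step 21
Reactants: 11 (R)-2-methylglycidol
Product: 27 sodium (S)-2-methyloxirane-2-carboxylate
Conditions: RuCl3 (2 mol%), NaIO4, NaHCO3, MeCN/EtOAc/H2O, 0 °C to rt
Reagents that add atoms: water, O; sodium hydrogencarbonate, [Na+].OC([O-])=O
Why: Catalytic RuO4 oxidation (RuCl3/NaIO4) of an epoxy alcohol should give the glycidic acid salt without opening the epoxide, and the quaternary stereocenter is not involved (R becomes S by priority only).

Step 22
Reactants: 27 sodium (S)-2-methyloxirane-2-carboxylate
Product: 28 (R)-3-chloro-2-hydroxy-2-methylpropanoic acid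
Conditions: HCl (4 M in dioxane), 0 °C to rt
Reagents that add atoms: hydrogen chloride, Cl
Why: Acid-mediated epoxide opening by chloride should occur by SN2 attack at the CH2 carbon, because positive charge cannot develop next to the carboxyl group, so the tertiary carbinol keeps its configuration and is (R) by the changed priorities.

Step 23
Reactants: 28 (R)-3-chloro-2-hydroxy-2-methylpropanoic acid; 26 (1S,4R,8R,10R)-C13 acetate
Product: 30 (1S,4R,8R,10R,2′R)-C8 chlorohydrin ester (furan stage), via mixed anhydride 29 (not isolated)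
Conditions: 2,4,6-trichlorobenzoyl chloride, Et3N, THF, 0 °C; then 26, DMAP, toluene, rt
Reagents that add atoms: none
Why: Yamaguchi esterification through the mixed anhydride and DMAP should acylate the secondary C8 hydroxyl, because the tertiary hydroxyls of the acid and of the hemiketal are too hindered to compete, and no stereocenter is touched.

Step 24
Reactants: 30 (1S,4R,8R,10R,2′R)-C8 chlorohydrin ester
Product: 32 γ-hydroxybutenolide (C6 epimers), via endoperoxide 31 (not isolated)
Conditions: O2, visible light, methylene blue (cat.), iPr2NEt, CH2Cl2, −78 °C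
Reagents that add atoms: oxygen, O=O
Why: Singlet oxygen should add across the furan by [4+2] cycloaddition, and the amine base should remove the only α-hydrogen (on C12) of the endoperoxide in a Kornblum–DeLaMare-type fragmentation, which places the lactone carbonyl at C12 and the hydroxyl at C6.

Step 25
Reactants: 32 γ-hydroxybutenolide
Product: 34 CNP0414417.2 (target), via acetoxybutenolide 33 (not isolated)
Conditions: Ac2O, Et3N, CH2Cl2, 0 °C to rt
Reagents that add atoms: none
Why: Acetylation of the lactol-type C6 hydroxyl and base-induced loss of acetic acid (dehydration of a γ-hydroxybutenolide to a γ-ylidenebutenolide) can only involve the C5 hydrogens, and the ten-membered ring should allow only the C5=C6 isomer with C4 cis to C7, which is the (E) geometry of the target.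

**Compound list**

1 | diethyl furan-3,4-dicarboxylate | CCOC(=O)c1cocc1C(=O)OCC | starting material
2 | furan-3,4-diyldimethanol | OCc1cocc1CO | intermediate
3 | [4-(tert-butyldiphenylsilyloxymethyl)furan-3-yl]methanol | OCc1cocc1CO[Si](c2ccccc2)(c3ccccc3)C(C)(C)C | intermediate
4 | 4-(tert-butyldiphenylsilyloxymethyl)furan-3-carbaldehyde | O=Cc1cocc1CO[Si](c2ccccc2)(c3ccccc3)C(C)(C)C | intermediate
5 | (S)-3-bromo-2-methylpropan-1-ol | OC[C@H](C)CBr | starting material
6 | (S)-(3-bromo-2-methylpropoxy)(tert-butyl)dimethylsilane | CC(C)(C)[Si](C)(C)OC[C@H](C)CBr | intermediate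
7 | (S)-[3-(tert-butyldimethylsilyloxy)-2-methylpropyl]magnesium bromide (formed in the flask) | CC(C)(C)[Si](C)(C)OC[C@H](C)C[Mg]Br | intermediate
8 | (1RS,3R)-4-(tert-butyldimethylsilyloxy)-1-[4-(tert-butyldiphenylsilyloxymethyl)furan-3-yl]-3-methylbutan-1-ol (C8 epimers) | CC(C)(C)[Si](C)(C)OC[C@H](C)CC(O)c1cocc1CO[Si](c2ccccc2)(c3ccccc3)C(C)(C)C | intermediate
9 | (R)-4-(tert-butyldimethylsilyloxy)-1-[4-(tert-butyldiphenylsilyloxymethyl)furan-3-yl]-3-methylbutan-1-one | CC(C)(C)[Si](C)(C)OC[C@H](C)CC(=O)c1cocc1CO[Si](c2ccccc2)(c3ccccc3)C(C)(C)C | intermediate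
10 | (1R,3R)-4-(tert-butyldimethylsilyloxy)-1-[4-(tert-butyldiphenylsilyloxymethyl)furan-3-yl]-3-methylbutan-1-ol, (8R,10R) | CC(C)(C)[Si](C)(C)OC[C@H](C)C[C@@H](O)c1cocc1CO[Si](c2ccccc2)(c3ccccc3)C(C)(C)C | intermediate
11 | (R)-2-methylglycidol, [(2R)-2-methyloxiran-2-yl]methanol | OC[C@]1(C)CO1 | starting material
12 | (S)-triethyl[(2-methyloxiran-2-yl)methoxy]silane | CC[Si](CC)(CC)OC[C@]1(C)CO1 | intermediate
13 | O8,C6-dilithio derivative of 10 (formed in the flask) | CC(C)(C)[Si](C)(C)OC[C@H](C)C[C@@H](O[Li])c1c([Li])occ1CO[Si](c2ccccc2)(c3ccccc3)C(C)(C)C | intermediate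
14 | (4S,8R,10R)-diol: 10 with CH2–C(CH3)(OH)–CH2OSiEt3 on furan C6 | CC(C)(C)[Si](C)(C)OC[C@H](C)C[C@@H](O)c1c(C[C@](C)(O)CO[Si](CC)(CC)CC)occ1CO[Si](c2ccccc2)(c3ccccc3)C(C)(C)C | intermediate
15 | (4S,8R,10R)-C8 tert-butyldimethylsilyl ether of 14 | CC(C)(C)[Si](C)(C)OC[C@H](C)C[C@@H](O[Si](C)(C)C(C)(C)C)c1c(C[C@](C)(O)CO[Si](CC)(CC)CC)occ1CO[Si](c2ccccc2)(c3ccccc3)C(C)(C)C | intermediate
16 | (4S,8R,10R)-α-hydroxy aldehyde (C3 aldehyde) | CC(C)(C)[Si](C)(C)OC[C@H](C)C[C@@H](O[Si](C)(C)C(C)(C)C)c1c(C[C@](C)(O)C=O)occ1CO[Si](c2ccccc2)(c3ccccc3)C(C)(C)C | intermediate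
17 | (4S,8R,10R)-tertiary vinyl carbinol | CC(C)(C)[Si](C)(C)OC[C@H](C)C[C@@H](O[Si](C)(C)C(C)(C)C)c1c(C[C@](C)(O)C=C)occ1CO[Si](c2ccccc2)(c3ccccc3)C(C)(C)C | intermediate
18 | (4S,8R,10R)-C1 primary alcohol | OC[C@H](C)C[C@@H](O[Si](C)(C)C(C)(C)C)c1c(C[C@](C)(O)C=C)occ1CO[Si](c2ccccc2)(c3ccccc3)C(C)(C)C | intermediate
19 | (4S,8R,10R)-C1 aldehyde | O=C[C@H](C)C[C@@H](O[Si](C)(C)C(C)(C)C)c1c(C[C@](C)(O)C=C)occ1CO[Si](c2ccccc2)(c3ccccc3)C(C)(C)C | intermediate
20 | (4S,8R,10R)-C1 allylic alcohol (C1 epimers) | C=CC(O)[C@H](C)C[C@@H](O[Si](C)(C)C(C)(C)C)c1c(C[C@](C)(O)C=C)occ1CO[Si](c2ccccc2)(c3ccccc3)C(C)(C)C | intermediate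
21 | (4S,8R,10R)-vinyl ketone with C4 vinyl carbinol (metathesis precursor) | C=CC(=O)[C@H](C)C[C@@H](O[Si](C)(C)C(C)(C)C)c1c(C[C@](C)(O)C=C)occ1CO[Si](c2ccccc2)(c3ccccc3)C(C)(C)C | intermediate
22 | (2Z,4S,8R,10R)-furan-fused ten-membered cis γ-hydroxy enone (formed in the flask) | O=C1/C=C\[C@@](C)(O)Cc2occ(CO[Si](c3ccccc3)(c4ccccc4)C(C)(C)C)c2[C@H](O[Si](C)(C)C(C)(C)C)C[C@H]1C | intermediate
23 | (1R,4S,8R,10R)-furan-fused 1,4-epoxy-bridged 2,5-dihydrofuran hemiketal | CC(C)(C)[Si](c4ccccc4)(c5ccccc5)OCc1coc2c1[C@H](O[Si](C)(C)C(C)(C)C)C[C@@H](C)[C@]3(O)C=C[C@@](C)(O3)C2 | intermediate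
24 | (1S,4R,8R,10R)-tetrahydrofuran hemiketal (C2–C3 saturated) | CC(C)(C)[Si](c4ccccc4)(c5ccccc5)OCc1coc2c1[C@H](O[Si](C)(C)C(C)(C)C)C[C@@H](C)[C@]3(O)CC[C@@](C)(O3)C2 | intermediate
25 | (1S,4R,8R,10R)-C8,C13-diol | OCc1coc2c1[C@H](O)C[C@@H](C)[C@]3(O)CC[C@@](C)(O3)C2 | intermediate
26 | (1S,4R,8R,10R)-C13 acetate with free C8 hydroxyl | CC(=O)OCc1coc2c1[C@H](O)C[C@@H](C)[C@]3(O)CC[C@@](C)(O3)C2 | intermediate
27 | sodium (S)-2-methyloxirane-2-carboxylate | [Na+].[O-]C(=O)[C@]1(C)CO1 | intermediate
28 | (R)-3-chloro-2-hydroxy-2-methylpropanoic acid | OC(=O)[C@@](C)(O)CCl | intermediate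
29 | mixed anhydride of 28 and 2,4,6-trichlorobenzoic acid (formed in the flask) | O=C(OC(=O)[C@@](C)(O)CCl)c1c(Cl)cc(Cl)cc1Cl | intermediate
30 | (1S,4R,8R,10R,2′R)-C8 chlorohydrin ester, furan stage | CC(=O)OCc1coc2c1[C@H](OC(=O)[C@@](C)(O)CCl)C[C@@H](C)[C@]3(O)CC[C@@](C)(O3)C2 | intermediate
31 | furan endoperoxide of 30 (formed in the flask) | CC(=O)OCC1=C2[C@H](OC(=O)[C@@](C)(O)CCl)C[C@@H](C)[C@]3(O)CC[C@@](C)(O3)CC24OOC1O4 | intermediate
32 | γ-hydroxybutenolide (C6 epimers) | CC(=O)OCC1=C2[C@H](OC(=O)[C@@](C)(O)CCl)C[C@@H](C)[C@]3(O)CC[C@@](C)(O3)CC2(O)OC1=O | intermediate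
33 | γ-acetoxybutenolide (formed in the flask) | CC(=O)OCC1=C2[C@H](OC(=O)[C@@](C)(O)CCl)C[C@@H](C)[C@]3(O)CC[C@@](C)(O3)CC2(OC(C)=O)OC1=O | intermediate
34 | CNP0414417.2, (1S,4R,5E,8R,10R,2′R) | CC(=O)OCC1=C2/C(=C\[C@@]3(C)CC[C@](O)(O3)[C@H](C)C[C@H]2OC(=O)[C@@](C)(O)CCl)OC1=O | target

**Step count**

Total: 25 steps. Longest linear sequence: 21 steps (steps 1–3, 5–7, 9–20, 23–25).

**Steps most likely to fail**

1. Step 17. The enone vinyl group is electron-poor and the carbinol vinyl group is hindered, so turnover may be slow. Intermolecular metathesis or catalyst decay could then win, or the ring could close to the E olefin, which cannot be trapped. The fallback changes the oxidation level at which the ring is closed and sets out from 20. Ring-closing metathesis of the diene 20 with RuCl2(H2IMes)(=CH-C6H4-2-OiPr) under the same dilution, where both vinyl groups sit on carbinols, should give the ten-membered cis ene-diol F1. MnO2 oxidation of its secondary allylic alcohol then gives the cis hydroxy enone 22, which closes by itself, and the route is rejoined at 23.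

2. Step 9. The chelated, aggregated dianion may open the hindered 2,2-disubstituted epoxide too slowly, so that protonation or decomposition of the furyllithium takes over. The fallback separates the regiochemical control from the C–C bond formation and sets out from 10. The same directed lithiation is quenched with I2 to give the C6 iodide F2, whose C8 hydroxyl is silylated (TBSOTf, 2,6-lutidine) to the silyl ether F3. Iodine–lithium exchange with t-BuLi at −78 °C gives the unchelated furyllithium F4, which with BF3·OEt2 and epoxide 12 should open the epoxide at its CH2 group. The route is rejoined at 15.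

3. Step 23. Acyl transfer from a hindered acid that carries a free tertiary hydroxyl may stall, and the amine bases may slowly close the chlorohydrin to the epoxide. The fallback introduces the chloride after the ester bond is formed and sets out from 26 and 27. Yamaguchi activation of the glycidate 27 gives the mixed anhydride F5, which should acylate 26 to the C8 glycidate ester F6. Opening of that epoxide at its CH2 carbon with LiCl and AcOH in THF then gives the chlorohydrin, and the route is rejoined at 30.

**Further compounds**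

F1 | step 17 | (2Z,4S,8R,10R)-furan-fused ten-membered ene-1,4-diol (C1 epimers) | OC1/C=C\[C@@](C)(O)Cc2occ(CO[Si](c3ccccc3)(c4ccccc4)C(C)(C)C)c2[C@H](O[Si](C)(C)C(C)(C)C)C[C@H]1C
F2 | step 9 | C6-iodo derivative of 10 | CC(C)(C)[Si](C)(C)OC[C@H](C)C[C@@H](O)c1c(I)occ1CO[Si](c2ccccc2)(c3ccccc3)C(C)(C)C
F3 | step 9 | C8 tert-butyldimethylsilyl ether of F2 | CC(C)(C)[Si](C)(C)OC[C@H](C)C[C@@H](O[Si](C)(C)C(C)(C)C)c1c(I)occ1CO[Si](c2ccccc2)(c3ccccc3)C(C)(C)C
F4 | step 9 | C6-lithio furan from F3 | CC(C)(C)[Si](C)(C)OC[C@H](C)C[C@@H](O[Si](C)(C)C(C)(C)C)c1c([Li])occ1CO[Si](c2ccccc2)(c3ccccc3)C(C)(C)C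
F5 | step 23 | mixed anhydride of (S)-2-methyloxirane-2-carboxylic acid and 2,4,6-trichlorobenzoic acid | O=C(OC(=O)[C@]1(C)CO1)c2c(Cl)cc(Cl)cc2Cl
F6 | step 23 | C8 (S)-2-methylglycidate ester of 26 | CC(=O)OCc1coc2c1[C@H](OC(=O)[C@]4(C)CO4)C[C@@H](C)[C@]3(O)CC[C@@](C)(O3)C2
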